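**Two ways.** Slowness is where I start, because partner B can go two ways in this flask and the useful way has the smaller constant. With substrate it gives open intermediate; with partner A it gives second intermediate. Those two couple to product, which crystallises above its solubility.

substrate 0.12 M (in portions, 4); partner A 0.132 M; partner B 0.180 M; time 80 s; the portions of substrate follow each other after 20 s, the first at the start

- amount of product at 80 s, in percent of the substrate charged
- amount of product if the flask were left three thousand times as long, in percent of the substrate charged

- what is said of product includes crystals
- crystals is a solid; its amount is given per volume of the solution
- run time (flask): 80 s

    substrate + partner B → open intermediate (k1 = 0.092 /M/s)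
    partner B + partner A → second intermediate (k2 = 0.55 /M/s)
    crystals ⇌ product, rate k3*(cs3 - [product]) while solid is left; crystals form when [product] > cs3 (cs3 = 0.066 M, k3 = 2.2 /s)
    open intermediate + second intermediate → product (k4 = 0.17 /M/s)

**Fastest rung.** Partner A lasts about 10.1 s against partner B, and at the start it takes partner B 26.3 times as fast as the first portion of substrate does. So I let partner A finish first and freeze partner B at the surplus, its charge minus the charge of partner A: 0.0480 M.

**Middle rung.** I freeze second intermediate near the charge of partner A. Open intermediate then couples pseudo-first-order, with a time τ of 44.6 s.

**Slowest rung.** Substrate on the surplus needs 226 s, which is longer than both earlier times and longer than the run, so I ignore its loss. Averaged over the run, the portions put 62.5 % of the charge in the flask, which makes 0.0265 M of open intermediate by 80 s. Steady making against the drain τ has coupled 53.5 % of that, so I commit to 11.8 %. In the long run I expect the surplus to end as product, 40.0 %. Since the surplus lies below the solubility 0.066 M, I expect no crystals.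

**Forecast and result.** The forecast, lower than mine on the first answer and higher on the second, gives 9.5 % and 41.5 %: “Partner A takes most of partner B early”. The simulation gives 9.90 % and 41.0 %.

**Surplus again.** At 80.0 s the flask reads a half-life of substrate, by its step with partner B, of 4.1 min, longer than the 36 s of open intermediate by its coupling, and 79.4 % of the substrate is still there; the surplus gives 2.62 min for that half-life, shorter than the reading, and partner B stands at 0.0307 M, below the surplus. In the flask with 0.72 M of partner B the surplus is 0.588 M, and summing the decay of the portions leaves 12.6 % of the substrate, where that flask holds 15.6 % at 80.0 s.

The constants used here are invented, and the outcome is calculated.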